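**Retrosynthetic overview**

1. Labels used below: C1 is the carbon of the eleven-membered ring that bears the exocyclic CH2; C2–C7 follow round that ring (methyl on C5); C8=C9 is the tetrasubstituted alkene (methyl on C9); C10 is the ring-fusion CH; C11 the CH bonded to C1; C12 the cyclopentane CH2; C13 the CHOAc carbon; C14 the quaternary carbon (C17 is its CH2OH); C15 the CHOH carbon; C16 the allylic CH2.
2. Enabling feature: the five-membered ring C10–C14 is a vinylcyclopentane. C10 carries C9 of the six-membered ring, and C9 is linked to C14 through C8–C16–C15. A (3+2) retron therefore opens it to a vinylcyclopropane (C10, C11, C12) and an alkene (C13=C14) tethered at the alpha-vinyl carbon.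
3. Key disconnection: C12–C13 and C10–C14, by a rhodium-catalysed intramolecular (3+2) cycloaddition of a cis-1,2-disubstituted vinylcyclopropane with an (E)-enol acetate. The C9 methyl is carried as an exocyclic CH2 and C8 as a ketone; both are returned afterwards.
4. Other disconnections: C7–C8 (B-alkyl Suzuki–Miyaura macrocyclisation of the enol triflate), C15–C16 (boron aldol), C8–C9 (Stille), C1–C2 (Grignard on a Weinreb amide), C1=CH2 (methylenation). Chirality comes from (S)-β-citronellene, an enantiopure cyclopropane hemiester and a reagent-controlled aldol.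
5. Ring order: cyclopropane (bought), then five- and six-membered rings together in the key step, then the eleven-membered ring.

Key step: step 14

Remarks:
- "Configured as in the target" means the SMILES shows the same sense at C5, C10, C11, C13, C14 and C15 as the target.
- Assumption on the chemistry: in step 12 the (+) enantiomer of Ipc2BCl is taken to give the (S)-carbinol at C15; if the sense proves opposite, the (−) reagent is used and nothing else changes.

**Route**

Step 1
Reactants: 1 (S)-β-citronellene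
Product: 3 (S)-4-methylhex-5-en-1-ol, via aldehyde 2 (not isolated)
Conditions: O3, CH2Cl2/MeOH, −78 °C, Sudan red 7B indicator; then NaBH4, −78 °C to rt
Reagents that add atoms: ozone (O=[O+][O-])
Why: Selective ozonolysis with reductive work-up should cleave the electron-rich trisubstituted alkene much faster than the monosubstituted vinyl group and leave the stereocentre untouched.

Step 2
Reactants: 3 (S)-4-methylhex-5-en-1-ol
Product: 4 (S)-6-bromo-3-methylhex-1-ene
Conditions: CBr4, PPh3, CH2Cl2, 0 °C
Reagents that add atoms: carbon tetrabromide (BrC(Br)(Br)Br)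
Why: The Appel reaction should convert the primary alcohol into the bromide under neutral conditions that spare the alkene and the stereocentre.

Step 3
Reactants: 5 (1S,2R)-2-(methoxycarbonyl)cyclopropane-1-carboxylic acid
Product: 7 methyl (1R,2S)-2-acetylcyclopropane-1-carboxylate, via acid chloride 6 (not isolated)
Conditions: (COCl)2, DMF (cat.), CH2Cl2, 0 °C to rt; then MeMgBr, Fe(acac)3 (3 mol %), THF, −78 °C
Reagents that add atoms: methylmagnesium bromide (C[Mg]Br)
Why: Iron-catalysed acylation of the acid chloride by the Grignard reagent should be far faster than attack on the methyl ester, so the methyl ketone forms with the cis-cyclopropane intact.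

Step 4
Reactants: 7 methyl (1R,2S)-2-acetylcyclopropane-1-carboxylate
Product: 9 methyl (1R,2S)-2-{1-[(trifluoromethanesulfonyl)oxy]ethenyl}cyclopropane-1-carboxylate, via potassium enolate 8 (not isolated)
Conditions: KN(SiMe3)2, THF, −78 °C; then PhNTf2, −78 to 0 °C
Reagents that add atoms: N-phenylbis(trifluoromethanesulfonimide) (O=S(=O)(N(c1ccccc1)S(=O)(=O)C(F)(F)F)C(F)(F)F)
Why: Kinetic enolisation at the methyl group (the cyclopropyl alpha-hydrogens are not removed) followed by O-triflation should give the terminal enol triflate, with low temperature and immediate trapping suppressing Claisen attack on the cis ester.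

Step 5
Reactants: 9 methyl (1R,2S)-2-{1-[(trifluoromethanesulfonyl)oxy]ethenyl}cyclopropane-1-carboxylate
Product: 10 1-{(1S,2R)-2-[methoxy(methyl)carbamoyl]cyclopropyl}ethenyl trifluoromethanesulfonate
Conditions: MeNHOMe·HCl, iPrMgCl, THF, −20 °C
Reagents that add atoms: N,O-dimethylhydroxylamine hydrochloride (CNOC.Cl)
Why: The magnesium amide of N,O-dimethylhydroxylamine should turn the methyl ester directly into the Weinreb amide at a temperature at which the vinyl triflate and the cyclopropane are stable.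

Step 6
Reactants: 10 1-{(1S,2R)-2-[methoxy(methyl)carbamoyl]cyclopropyl}ethenyl trifluoromethanesulfonate; 4 (S)-6-bromo-3-methylhex-1-ene
Product: 12 1-{(1S,2R)-2-[(5S)-5-methylhept-6-enoyl]cyclopropyl}ethenyl trifluoromethanesulfonate, via Grignard reagent 11 (not isolated)
Conditions: Mg, THF, rt; then 10, THF, −20 to 0 °C
Reagents that add atoms: none
Why: Weinreb ketone synthesis, in which the Grignard reagent adds once through the chelated tetrahedral intermediate while the vinyl triflate is inert in the absence of a catalyst, should form the C1–C2 bond.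

Step 7
Reactants: 12 1-{(1S,2R)-2-[(5S)-5-methylhept-6-enoyl]cyclopropyl}ethenyl trifluoromethanesulfonate
Product: 13 1-[(1S,2R)-2-{2-[(4S)-4-methylhex-5-en-1-yl]-1,3-dioxolan-2-yl}cyclopropyl]ethenyl trifluoromethanesulfonate
Conditions: (TMSOCH2)2, TMSOTf (5 mol %), CH2Cl2, −78 to −20 °C
Reagents that add atoms: 1,2-bis(trimethylsilyloxy)ethane (C[Si](C)(C)OCCO[Si](C)(C)C)
Why: Noyori ketalisation should protect the C1 ketone without heating, which removes the carbonyl that would direct cyclopropane cleavage to the C10–C11 bond and closes the retro-Claisen pathway of cis-2-vinylcyclopropyl ketones.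

Step 8
Reactants: 13 1-[(1S,2R)-2-{2-[(4S)-4-methylhex-5-en-1-yl]-1,3-dioxolan-2-yl}cyclopropyl]ethenyl trifluoromethanesulfonate
Product: 15 3-[(1S,2R)-2-{2-[(4S)-4-methylhex-5-en-1-yl]-1,3-dioxolan-2-yl}cyclopropyl]but-3-en-2-one, via ethoxydiene 14 (not isolated)
Conditions: tributyl(1-ethoxyvinyl)stannane, Pd(PPh3)4 (5 mol %), LiCl, THF, 65 °C; then 0.5 M HCl (aq), THF, 0 °C
Reagents that add atoms: tributyl(1-ethoxyvinyl)stannane (CCCC[Sn](CCCC)(CCCC)C(=C)OCC); water (O)
Why: Stille coupling with the acetyl-anion equivalent should give a 2-ethoxydiene whose enol ether is hydrolysed by cold dilute acid much faster than the dioxolane, unveiling the 1-cyclopropylvinyl methyl ketone (C8, C16).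

Step 9
Reactants: 16 2-(hydroxymethyl)propane-1,3-diol
Product: 17 2-{[(tert-butyldiphenylsilyl)oxy]methyl}propane-1,3-diol
Conditions: TBDPSCl (0.4 equiv), imidazole, DMF, 0 °C
Reagents that add atoms: tert-butyl(chloro)diphenylsilane (CC(C)(C)[Si](Cl)(c1ccccc1)c1ccccc1)
Why: With the symmetric triol in excess, silylation of one of three equivalent primary hydroxyls should give the mono-ether (statistical monoprotection).

Step 10
Reactants: 17 2-{[(tert-butyldiphenylsilyl)oxy]methyl}propane-1,3-diol
Product: 18 2-{[(tert-butyldiphenylsilyl)oxy]methyl}propanedial (held as its enol)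
Conditions: Dess–Martin periodinane (2.5 equiv), NaHCO3, CH2Cl2, 0 °C to rt
Reagents that add atoms: none
Why: Dess–Martin oxidation of both primary alcohols should give the 2-substituted malondialdehyde, which is stabilised as its hydrogen-bonded enol.

Step 11
Reactants: 18 2-{[(tert-butyldiphenylsilyl)oxy]methyl}propanedial
Product: 19 (E)-2-{[(tert-butyldiphenylsilyl)oxy]methyl}-3-oxoprop-1-en-1-yl acetate
Conditions: Ac2O, pyridine, DMAP (cat.), CH2Cl2, 0 °C to rt
Reagents that add atoms: acetic anhydride (CC(=O)OC(C)=O)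
Why: O-acetylation of the enol should give the push–pull enol acetate, which equilibrates by addition–elimination to the E isomer with acetoxy anti to the formyl group, the geometry that later places O13 cis to C17.

Step 12
Reactants: 15 3-[(1S,2R)-2-{2-[(4S)-4-methylhex-5-en-1-yl]-1,3-dioxolan-2-yl}cyclopropyl]but-3-en-2-one; 19 (E)-2-{[(tert-butyldiphenylsilyl)oxy]methyl}-3-oxoprop-1-en-1-yl acetate
Product: 21 (1E,3S)-aldol adduct (C15 carbinol), via boron enolate 20 (not isolated)
Conditions: (+)-Ipc2BCl, Et3N, Et2O, −78 to 0 °C; then 19, −78 to −20 °C; MeOH, pH 7 buffer, diethanolamine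
Reagents that add atoms: none
Why: In this diisopinocampheylboron-mediated aldol reaction the methyl ketone is enolised regiospecifically and should add 1,2 to the enal through a chair transition state, the chiral ligands on boron setting C15 (reagent control), while the non-oxidative work-up spares enone and enol acetate.

Step 13
Reactants: 21 (1E,3S)-aldol adduct
Product: 22 (1E,3S)-3-[(tert-butyldimethylsilyl)oxy]-2-{[(tert-butyldiphenylsilyl)oxy]methyl}-6-[(1S,2R)-2-{2-[(4S)-4-methylhex-5-en-1-yl]-1,3-dioxolan-2-yl}cyclopropyl]-5-oxohepta-1,6-dien-1-yl acetate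
Conditions: TBSOTf, 2,6-lutidine, CH2Cl2, −78 °C
Reagents that add atoms: tert-butyldimethylsilyl trifluoromethanesulfonate (CC(C)(C)[Si](C)(C)OS(=O)(=O)C(F)(F)F)
Why: Low-temperature silylation should cap the beta-hydroxy ketone before dehydration or acyl transfer can occur (silyl ether formation).

Step 14
Reactants: 22 cis-vinylcyclopropane enone carrying the (E)-enol acetate
Product: 23 cis-fused bicyclic cycloadduct (C8 ketone, C9 exocyclic methylene, C13 acetate)
Conditions: [Rh(cod)Cl]2 (5 mol %), dppm (10 mol %), AgSbF6 (10 mol %), 1,2-dichloroethane, 85 °C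
Reagents that add atoms: none
Why: Proposed new method: monovalent rhodium should insert into the less hindered C10–C12 bond of the vinylcyclopropane to give a trivalent sigma-alkyl(pi-allyl)rhodium species (allyl = C10–C9–exocyclic CH2, sigma bond at C12), the tethered enol acetate then inserts with C14 bonding to the allyl terminus C10 and rhodium moving to C13, and C(sp3)–C(sp3) reductive elimination joins C12 to C13; the closest known reaction type is the rhodium-catalysed intramolecular (3+2) cycloaddition of vinylcyclopropanes that carry the alkene tether on the alpha carbon of the vinyl group, which has not been shown for a trisubstituted enol ester or for a 1,2-cis-disubstituted cyclopropane. The six-membered ring closes by bond formation between the allyl terminus C10 and the internal alkene carbon C14, which the three-atom tether C8–C16–C15 on the central allyl carbon C9 holds in place (the exocyclic methylene stays on C9), and the five-membered ring closes by reductive elimination from the rhodacyclohexane C10–C11–C12–Rh–C13–C14. C10 is re-formed with retention because rhodium enters and delivers C14 on the face from which C12 left, so the cis relation of the cyclopropane substituents becomes the cis relation of C9 and C1 on the cyclopentane, and C11 is not touched. C14 and C13 follow from suprafacial addition to the (E)-enol acetate within a cis-fused metallacycle (acetoxy cis to the silyloxymethyl group), and the pre-set C15 silyl ether can sit pseudo-equatorial in the chair-like tether, so its configuration is the matched one. The step needs fused (3+2) over bridged (5+2) cycloaddition, which the alpha-tether is known to favour, cleavage of C10–C12 and not C10–C11, which the bulky ketal on C11 should secure, and insertion faster than beta-hydride elimination, for which the hydrogen-free quaternary C14 and chelation of rhodium by the acetate at C13 are relied on.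

Step 15
Reactants: 23 cis-fused bicyclic cycloadduct
Product: 25 bicyclic enol triflate (C8–OTf, C9–CH3), via lithium enolate 24 (not isolated)
Conditions: LiBH(s-Bu)3, THF, −78 °C; then PhNTf2, −78 to 0 °C
Reagents that add atoms: N-phenylbis(trifluoromethanesulfonimide) (O=S(=O)(N(c1ccccc1)S(=O)(=O)C(F)(F)F)C(F)(F)F)
Why: Conjugate reduction with enolate trapping should turn the exocyclic CH2 into the C9 methyl and give regiospecifically the C8–C9 enolate, which is triflated on oxygen to fix the tetrasubstituted alkene position.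

Step 16
Reactants: 25 bicyclic enol triflate
Product: 27 macrocyclic ketal (tricyclic skeleton complete), via alkylborane 26 (not isolated)
Conditions: 9-BBN-H, THF, 0 °C to rt; then Pd(dppf)Cl2 (10 mol %), AsPh3, Cs2CO3, DMF/THF/H2O, 50 °C, 1 mM
Reagents that add atoms: none
Why: 9-BBN should hydroborate only the monosubstituted terminal alkene, and the B-alkyl borane should then couple intramolecularly with the enol triflate under high dilution (B-alkyl Suzuki–Miyaura macrocyclisation), closing the eleven-membered ring at C7–C8 with the alkene geometry fixed by the six-membered ring.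

Step 17
Reactants: 27 macrocyclic ketal
Product: 28 macrocyclic C1 ketone
Conditions: 1 M HCl (aq)/THF (1:5), rt
Reagents that add atoms: water (O)
Why: Acetal hydrolysis under mild aqueous acid should free the C1 ketone while the acetate and the hindered silyl ethers survive.

Step 18
Reactants: 28 macrocyclic C1 ketone
Product: 29 bis-silyl ether of the target
Conditions: Zn, CH2Br2, TiCl4, THF/CH2Cl2, 0 °C to rt
Reagents that add atoms: dibromomethane (BrCBr)
Why: Takai–Lombardo methylenation is non-basic and selective for ketones over esters, so C1=CH2 should be installed without epimerising C11 or touching the acetate.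

Step 19
Reactants: 29 bis-silyl ether of the target
Product: 30 CNP0228496.1
Conditions: HF·pyridine, pyridine, THF, 0 °C to rt
Reagents that add atoms: none
Why: Buffered fluoride desilylation should remove both silyl ethers without acyl migration or isomerisation of the exocyclic alkene.

**Compound list**

1 | (S)-3,7-dimethylocta-1,6-diene, (S)-β-citronellene | C=C[C@@H](C)CCC=C(C)C | starting material
2 | (S)-4-methylhex-5-enal | C=C[C@@H](C)CCC=O | intermediate
3 | (S)-4-methylhex-5-en-1-ol | C=C[C@@H](C)CCCO | intermediate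
4 | (S)-6-bromo-3-methylhex-1-ene | C=C[C@@H](C)CCCBr | intermediate
5 | (1S,2R)-2-(methoxycarbonyl)cyclopropane-1-carboxylic acid (commercial; also accessible by enzymatic desymmetrisation of the meso dimethyl ester) | OC(=O)[C@@H]1[C@H](C(=O)OC)C1 | starting material
6 | methyl (1R,2S)-2-(chlorocarbonyl)cyclopropane-1-carboxylate | ClC(=O)[C@@H]1[C@H](C(=O)OC)C1 | intermediate
7 | methyl (1R,2S)-2-acetylcyclopropane-1-carboxylate | CC(=O)[C@@H]1[C@H](C(=O)OC)C1 | intermediate
8 | potassium 1-[(1S,2R)-2-(methoxycarbonyl)cyclopropyl]ethen-1-olate | C=C(O[K])[C@@H]1[C@H](C(=O)OC)C1 | intermediate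
9 | methyl (1R,2S)-2-{1-[(trifluoromethanesulfonyl)oxy]ethenyl}cyclopropane-1-carboxylate | C=C(OS(=O)(=O)C(F)(F)F)[C@@H]1[C@H](C(=O)OC)C1 | intermediate
10 | 1-{(1S,2R)-2-[methoxy(methyl)carbamoyl]cyclopropyl}ethenyl trifluoromethanesulfonate | C=C(OS(=O)(=O)C(F)(F)F)[C@@H]1[C@H](C(=O)N(C)OC)C1 | intermediate
11 | [(4S)-4-methylhex-5-en-1-yl]magnesium bromide | C=C[C@@H](C)CCC[Mg]Br | intermediate
12 | 1-{(1S,2R)-2-[(5S)-5-methylhept-6-enoyl]cyclopropyl}ethenyl trifluoromethanesulfonate | C=C(OS(=O)(=O)C(F)(F)F)[C@@H]1[C@H](C(=O)CCC[C@H](C)C=C)C1 | intermediate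
13 | 1-[(1S,2R)-2-{2-[(4S)-4-methylhex-5-en-1-yl]-1,3-dioxolan-2-yl}cyclopropyl]ethenyl trifluoromethanesulfonate | C=C(OS(=O)(=O)C(F)(F)F)[C@@H]1[C@H](C2(CCC[C@H](C)C=C)OCCO2)C1 | intermediate
14 | 2-[(1R,2S)-2-(3-ethoxybuta-1,3-dien-2-yl)cyclopropyl]-2-[(4S)-4-methylhex-5-en-1-yl]-1,3-dioxolane | C=C(OCC)C(=C)[C@@H]1[C@H](C2(CCC[C@H](C)C=C)OCCO2)C1 | intermediate
15 | 3-[(1S,2R)-2-{2-[(4S)-4-methylhex-5-en-1-yl]-1,3-dioxolan-2-yl}cyclopropyl]but-3-en-2-one | CC(=O)C(=C)[C@@H]1[C@H](C2(CCC[C@H](C)C=C)OCCO2)C1 | intermediate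
16 | 2-(hydroxymethyl)propane-1,3-diol | OCC(CO)CO | starting material
17 | 2-{[(tert-butyldiphenylsilyl)oxy]methyl}propane-1,3-diol | OCC(CO)CO[Si](c1ccccc1)(c1ccccc1)C(C)(C)C | intermediate
18 | 2-{[(tert-butyldiphenylsilyl)oxy]methyl}propanedial (held as its enol) | O=CC(C=O)CO[Si](c1ccccc1)(c1ccccc1)C(C)(C)C | intermediate
19 | (E)-2-{[(tert-butyldiphenylsilyl)oxy]methyl}-3-oxoprop-1-en-1-yl acetate (acetoxy trans to CHO) | CC(=O)O/C=C(/C=O)CO[Si](c1ccccc1)(c1ccccc1)C(C)(C)C | intermediate
20 | diisopinocampheylboron enolate of 15 (O-boron enolate at C8, terminal CH2 = C16; isopinocampheyl groups as in (+)-Ipc2BCl) | C=C(OB([C@H]1C[C@H]2C[C@@H]([C@@H]1C)C2(C)C)[C@H]1C[C@H]2C[C@@H]([C@@H]1C)C2(C)C)C(=C)[C@@H]1[C@H](C2(CCC[C@H](C)C=C)OCCO2)C1 | intermediate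
21 | (1E,3S)-2-{[(tert-butyldiphenylsilyl)oxy]methyl}-3-hydroxy-6-[(1S,2R)-2-{2-[(4S)-4-methylhex-5-en-1-yl]-1,3-dioxolan-2-yl}cyclopropyl]-5-oxohepta-1,6-dien-1-yl acetate | CC(=O)O/C=C(/[C@@H](O)CC(=O)C(=C)[C@@H]1[C@H](C2(CCC[C@H](C)C=C)OCCO2)C1)CO[Si](c1ccccc1)(c1ccccc1)C(C)(C)C | intermediate
22 | (1E,3S)-3-[(tert-butyldimethylsilyl)oxy]-2-{[(tert-butyldiphenylsilyl)oxy]methyl}-6-[(1S,2R)-2-{2-[(4S)-4-methylhex-5-en-1-yl]-1,3-dioxolan-2-yl}cyclopropyl]-5-oxohepta-1,6-dien-1-yl acetate | CC(=O)O/C=C(/[C@@H](O[Si](C)(C)C(C)(C)C)CC(=O)C(=C)[C@@H]1[C@H](C2(CCC[C@H](C)C=C)OCCO2)C1)CO[Si](c1ccccc1)(c1ccccc1)C(C)(C)C | intermediate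
23 | cis-fused bicyclo[4.3.0]nonanone cycloadduct: six-membered ring C8(=O)–C9(=CH2)–C10–C14–C15–C16, five-membered ring C10–C11–C12–C13–C14; C11 carries the 2-[(4S)-4-methylhex-5-en-1-yl]-1,3-dioxolan-2-yl group, C13 OAc, C14 CH2OTBDPS, C15 OTBS; configured as in the target | O=C1C(=C)[C@@H]2[C@H](C3(CCC[C@H](C)C=C)OCCO3)C[C@@H](OC(C)=O)[C@]2(CO[Si](c4ccccc4)(c4ccccc4)C(C)(C)C)[C@@H](O[Si](C)(C)C(C)(C)C)C1 | intermediate
24 | lithium C8–C9 enolate from 1,4-reduction of 23 (C9 now carries CH3) | [Li]OC1=C(C)[C@@H]2[C@H](C3(CCC[C@H](C)C=C)OCCO3)C[C@@H](OC(C)=O)[C@]2(CO[Si](c4ccccc4)(c4ccccc4)C(C)(C)C)[C@@H](O[Si](C)(C)C(C)(C)C)C1 | intermediate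
25 | bicyclic enol triflate: as 23 but with C8(OTf)=C9(CH3) | FC(F)(F)S(=O)(=O)OC1=C(C)[C@@H]2[C@H](C3(CCC[C@H](C)C=C)OCCO3)C[C@@H](OC(C)=O)[C@]2(CO[Si](c4ccccc4)(c4ccccc4)C(C)(C)C)[C@@H](O[Si](C)(C)C(C)(C)C)C1 | intermediate
26 | B-alkyl-9-borabicyclo[3.3.1]nonane from 25 (boron on C7) | FC(F)(F)S(=O)(=O)OC1=C(C)[C@@H]2[C@H](C3(CCC[C@H](C)CCB4C5CCCC4CCC5)OCCO3)C[C@@H](OC(C)=O)[C@]2(CO[Si](c4ccccc4)(c4ccccc4)C(C)(C)C)[C@@H](O[Si](C)(C)C(C)(C)C)C1 | intermediate
27 | macrocyclic ketal: target skeleton with C1 as 1,3-dioxolane, C15 OTBS, C17 OTBDPS, C13 OAc; configured as in the target | O1CCOC12CCC[C@H](C)CCC3=C(C)[C@@H]4[C@H]2C[C@@H](OC(C)=O)[C@]4(CO[Si](c5ccccc5)(c5ccccc5)C(C)(C)C)[C@@H](O[Si](C)(C)C(C)(C)C)C3 | intermediate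
28 | macrocyclic C1 ketone: as 27 with C1=O | O=C1CCC[C@H](C)CCC2=C(C)[C@@H]3[C@H]1C[C@@H](OC(C)=O)[C@]3(CO[Si](c4ccccc4)(c4ccccc4)C(C)(C)C)[C@@H](O[Si](C)(C)C(C)(C)C)C2 | intermediate
29 | target with O15 as TBS ether and O17 as TBDPS ether | C=C1CCC[C@H](C)CCC2=C(C)[C@@H]3[C@H]1C[C@@H](OC(C)=O)[C@]3(CO[Si](c4ccccc4)(c4ccccc4)C(C)(C)C)[C@@H](O[Si](C)(C)C(C)(C)C)C2 | intermediate
30 | CNP0228496.1: (5S,10S,11R,13R,14R,15S)-13-acetoxy triol monoacetate with C1=CH2, C8=C9, C15–OH and C17–OH | C=C1CCC[C@H](C)CCC2=C(C)[C@@H]3[C@H]1C[C@@H](OC(C)=O)[C@]3(CO)[C@@H](O)C2 | target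

**Count and risks**

Total steps: 19. Longest linear sequence: 14 steps (5 to 30, steps 3–8 and 12–19).

Steps most likely to fail:

Step 14 (carries the label). The trisubstituted enol acetate may insert too slowly, so that beta-hydride elimination opens the rhodacycle to a diene. The allyl unit may also lose its facial memory by sigma–pi–sigma isomerisation before insertion, which would erode the C10/C11 cis relationship. The fallback, which uses known reaction types only, sets out from 15 and comes back at 27; it puts the C13 oxygen on late by hydroxyl-directed C–H functionalisation. 2-Methylenepropane-1,3-diol is monosilylated (TESCl, imidazole) to 2-{[(triethylsilyl)oxy]methyl}prop-2-en-1-ol F1 and oxidised (MnO2) to 2-{[(triethylsilyl)oxy]methyl}prop-2-enal F2. Boron enolate 20, made from 15 as in step 12, adds to F2 to give aldol adduct F3, which is silylated (TBSOTf, 2,6-lutidine) to bis-silyl ether F4. F4 carries an unfunctionalised 1,1-disubstituted alkene, the partner type for which the rhodium (3+2) cycloaddition is established, and under the conditions of step 14 should give all-carbon cycloadduct F5 (C13 as CH2). Conjugate reduction and triflation as in step 15 lead through lithium enolate F6 to enol triflate F7. Hydroboration and Suzuki–Miyaura macrocyclisation as in step 16 lead through alkylborane F8 to macrocyclic ketal F9. Brief treatment with HF·pyridine at 0 °C removes only the triethylsilyl group and frees primary alcohol F10. Et2SiH2 with [Ir(cod)OMe]2 converts it into hydridosilyl ether F11. Iridium-catalysed silylation of the gamma C–H bond ([Ir(cod)OMe]2, 3,4,7,8-tetramethyl-1,10-phenanthroline, norbornene, THF, 100 °C) should then close oxasilolane F12 on the C13–H bond that is cis to C17. Tamao–Fleming oxidation (H2O2, KHCO3, KF) gives 1,3-diol F13 with retention at C13. The primary hydroxyl is silylated (TBDPSCl, imidazole) to silyl ether alcohol F14, and acetylation of the C13 hydroxyl (Ac2O, DMAP) returns 27.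

Step 16. Strain in the bridged eleven-membered ring may slow the intramolecular coupling so that oligomerisation, protodeboronation or beta-hydride elimination of the alkylpalladium species take over. The fallback sets out from 25 and comes back at 27; it closes the ring by metathesis instead. Stille coupling of 25 with tributyl(vinyl)stannane (Pd(PPh3)4, LiCl) gives triene F15. Ring-closing metathesis between the new vinyl group and the terminal alkene (second-generation Grubbs catalyst, high dilution, toluene, 80 °C) gives macrocyclic diene F16 with loss of ethene; the vinyl CH takes the place of C7. Diimide (TsNHNH2, NaOAc) reduces only the disubstituted alkene and gives 27.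

Step 12. Facial selectivity at C15 rests on reagent control alone and may be poor with a beta-acetoxy enal; acyl transfer from the enol acetate or conjugate addition–elimination may also compete with 1,2-addition. The fallback sets out from 19 and 13 and comes back at 22; it sets C15 on the small fragment and moves the fragment union to C8–C9. A catalytic enantioselective Mukaiyama aldol reaction of 19 with 1-(ethylsulfanyl)-1-(trimethylsilyloxy)ethene (Ti(OiPr)4 with a binaphthyl Schiff-base ligand and 3,5-di-tert-butylsalicylic acid) gives hydroxy thioester F17. Silylation (TBSOTf) gives silyloxy thioester F18, and Fukuyama reduction (Et3SiH, Pd/C) gives aldehyde F19. Nozaki–Hiyama–Kishi coupling of F19 with vinyl triflate 13 (CrCl2, NiCl2 cat., DMF) gives allylic alcohol F20 as both C8 epimers, and Dess–Martin oxidation converges them on 22.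

Further compounds
F1 | step 14 | 2-{[(triethylsilyl)oxy]methyl}prop-2-en-1-ol | C=C(CO)CO[Si](CC)(CC)CC
F2 | step 14 | 2-{[(triethylsilyl)oxy]methyl}prop-2-enal | C=C(C=O)CO[Si](CC)(CC)CC
F3 | step 14 | aldol adduct (as 21 but C13 is =CH2 and O17 carries triethylsilyl; C15 S) | C=C(CO[Si](CC)(CC)CC)[C@@H](O)CC(=O)C(=C)[C@@H]1[C@H](C2(CCC[C@H](C)C=C)OCCO2)C1
F4 | step 14 | bis-silyl ether (F3 with O15 as TBS ether) | C=C(CO[Si](CC)(CC)CC)[C@@H](O[Si](C)(C)C(C)(C)C)CC(=O)C(=C)[C@@H]1[C@H](C2(CCC[C@H](C)C=C)OCCO2)C1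
F5 | step 14 | all-carbon cycloadduct (as 23 but C13 is CH2 and O17 carries triethylsilyl) | O=C1C(=C)[C@@H]2[C@H](C3(CCC[C@H](C)C=C)OCCO3)CC[C@]2(CO[Si](CC)(CC)CC)[C@@H](O[Si](C)(C)C(C)(C)C)C1
F6 | step 14 | lithium enolate (from 1,4-reduction of F5) | [Li]OC1=C(C)[C@@H]2[C@H](C3(CCC[C@H](C)C=C)OCCO3)CC[C@]2(CO[Si](CC)(CC)CC)[C@@H](O[Si](C)(C)C(C)(C)C)C1
F7 | step 14 | enol triflate (C8–OTf, C9–CH3, C13 as CH2) | FC(F)(F)S(=O)(=O)OC1=C(C)[C@@H]2[C@H](C3(CCC[C@H](C)C=C)OCCO3)CC[C@]2(CO[Si](CC)(CC)CC)[C@@H](O[Si](C)(C)C(C)(C)C)C1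
F8 | step 14 | alkylborane (9-BBN adduct of F7, boron on C7) | FC(F)(F)S(=O)(=O)OC1=C(C)[C@@H]2[C@H](C3(CCC[C@H](C)CCB4C5CCCC4CCC5)OCCO3)CC[C@]2(CO[Si](CC)(CC)CC)[C@@H](O[Si](C)(C)C(C)(C)C)C1
F9 | step 14 | macrocyclic ketal (as 27 but C13 is CH2 and O17 carries triethylsilyl) | O1CCOC12CCC[C@H](C)CCC3=C(C)[C@@H]4[C@H]2CC[C@]4(CO[Si](CC)(CC)CC)[C@@H](O[Si](C)(C)C(C)(C)C)C3
F10 | step 14 | primary alcohol (F9 with free C17–OH) | O1CCOC12CCC[C@H](C)CCC3=C(C)[C@@H]4[C@H]2CC[C@]4(CO)[C@@H](O[Si](C)(C)C(C)(C)C)C3
F11 | step 14 | hydridosilyl ether (O17–SiHEt2) | O1CCOC12CCC[C@H](C)CCC3=C(C)[C@@H]4[C@H]2CC[C@]4(CO[SiH](CC)CC)[C@@H](O[Si](C)(C)C(C)(C)C)C3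
F12 | step 14 | oxasilolane (ring C17–O–SiEt2–C13–C14, silicon on the C13 face cis to C17) | O1CCOC12CCC[C@H](C)CCC3=C(C)[C@@H]4[C@H]2C[C@@H]5[C@]4(CO[Si]5(CC)CC)[C@@H](O[Si](C)(C)C(C)(C)C)C3
F13 | step 14 | 1,3-diol (free C13–OH and C17–OH, O15 as TBS ether) | O1CCOC12CCC[C@H](C)CCC3=C(C)[C@@H]4[C@H]2C[C@@H](O)[C@]4(CO)[C@@H](O[Si](C)(C)C(C)(C)C)C3
F14 | step 14 | silyl ether alcohol (27 lacking the acetyl group) | O1CCOC12CCC[C@H](C)CCC3=C(C)[C@@H]4[C@H]2C[C@@H](O)[C@]4(CO[Si](c5ccccc5)(c5ccccc5)C(C)(C)C)[C@@H](O[Si](C)(C)C(C)(C)C)C3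
F15 | step 16 | triene (25 with vinyl in place of OTf on C8) | C=CC1=C(C)[C@@H]2[C@H](C3(CCC[C@H](C)C=C)OCCO3)C[C@@H](OC(C)=O)[C@]2(CO[Si](c4ccccc4)(c4ccccc4)C(C)(C)C)[C@@H](O[Si](C)(C)C(C)(C)C)C1
F16 | step 16 | macrocyclic diene (27 with a C6=C7 double bond, either geometry) | O1CCOC12CCC[C@H](C)C=CC3=C(C)[C@@H]4[C@H]2C[C@@H](OC(C)=O)[C@]4(CO[Si](c5ccccc5)(c5ccccc5)C(C)(C)C)[C@@H](O[Si](C)(C)C(C)(C)C)C3
F17 | step 12 | hydroxy thioester (S-ethyl thioester at C8, C15 S, E enol acetate) | CC(=O)O/C=C(/[C@@H](O)CC(=O)SCC)CO[Si](c1ccccc1)(c1ccccc1)C(C)(C)C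
F18 | step 12 | silyloxy thioester (F17 with O15 as TBS ether) | CC(=O)O/C=C(/[C@@H](O[Si](C)(C)C(C)(C)C)CC(=O)SCC)CO[Si](c1ccccc1)(c1ccccc1)C(C)(C)C
F19 | step 12 | aldehyde (C8 as CHO) | CC(=O)O/C=C(/[C@@H](O[Si](C)(C)C(C)(C)C)CC=O)CO[Si](c1ccccc1)(c1ccccc1)C(C)(C)C
F20 | step 12 | allylic alcohol (22 with C8 as CHOH, both epimers) | CC(=O)O/C=C(/[C@@H](O[Si](C)(C)C(C)(C)C)CC(O)C(=C)[C@@H]1[C@H](C2(CCC[C@H](C)C=C)OCCO2)C1)CO[Si](c1ccccc1)(c1ccccc1)C(C)(C)C
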